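**Retrosynthetic overview**
- The free 15-OH comes from selective removal of the primary acetate of a 7,15-diacetate. The C3 methylene comes from a C3 ketone left by the radical initiator.
- Key disconnection: C4–C5 and C9–C10 are made in one operation, an oxidative radical bicyclisation of an acyclic E,E,E-triene that already carries all the oxygen. Ring A closes first, then ring B, and loss of an H from C17 gives the exocyclic alkene. This is the same bond set, order and termination as geranylgeranyl diphosphate → copalyl diphosphate.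
- The C19 ester enters as part of the initiating β-keto ester. The C7 acetate enters as the only stereocentre made by reagent control.
- The chain is assembled from methyl 2-methylacetoacetate (C2–C4, C18, C19), a prenyl unit (C1, C5, C6, C10, C20) and geranyl acetate (C7–C9, C11–C17).

Assumption: labdane numbering is used (ring A = C1–C5 and C10, ring B = C5–C10). The SMILES reads as 4S,5R,7S,9R,10R,13E, that is the normal labdane series with an axial 19-ester and an equatorial 7β-acetate.

**Step 1**
Reactants: 1 geranyl acetate
Product: 2 (2E,6E)-3,7-dimethyl-8-oxoocta-2,6-dien-1-yl acetate (8-oxogeranyl acetate)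
Conditions: SeO2 (1.1 equiv), 1,4-dioxane, 80 °C
Reagents that add atoms: selenium dioxide, O=[Se]=O
Why: Riley allylic oxidation (ene reaction, then [2,3]-sigmatropic shift) attacks only the electron-rich distal alkene, at the methyl trans to the chain, so the E-enal forms and the alkene deactivated by the allylic acetate is untouched; no stereocentre is made.

**Step 2**
Reactants: 3 prenyl bromide
Product: 5 4,4,5,5-tetramethyl-2-(2-methylbut-3-en-2-yl)-1,3,2-dioxaborolane, via prenylmagnesium bromide 4 (not isolated)
Conditions: Mg, THF, 0 °C; pinacolborane, −78 °C; cold quench, distillation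
Reagents that add atoms: pinacolborane, [H]B1OC(C)(C)C(C)(C)O1
Why: Borylation of an allyl Grignard reagent with pinacolborane (hydride as leaving group) takes place at the γ-carbon under kinetic control at low temperature and gives the tertiary "reverse-prenyl" boronate; no stereocentre is made.

**Step 3**
Reactants: 2 8-oxogeranyl acetate, 5 tertiary boronate
Product: 7 (2E,6E,8S)-3,7,11-trimethyldodeca-2,6,10-triene-1,8-diyl diacetate, via pinacol borate ester 6 (not isolated)
Conditions: (S)-TRIP [(S)-3,3'-bis(2,4,6-triisopropylphenyl)-1,1'-binaphthyl-2,2'-diyl hydrogen phosphate, 5 mol%], toluene, 4 Å sieves, −30 °C; then Ac2O, DMAP (10 mol%), rt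
Reagents that add atoms: acetic anhydride, CC(=O)OC(C)=O
Why: In this chiral-phosphoric-acid-catalysed allylboration through a closed chair transition state, the tertiary boronate transfers its CH2 terminus, so the linear prenyl adduct forms with no E/Z question, and (S)-TRIP should set C7 (chain C8) as S, by analogy with (R)-TRIP giving R-carbinols from aryl and alkenyl aldehydes; the borate is acetylated in the same pot.

**Step 4**
Reactants: 7 diacetate triene
Product: 8 (2E,6E,8S,10E)-12-hydroxy-3,7,11-trimethyldodeca-2,6,10-triene-1,8-diyl diacetate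
Conditions: SeO2 (0.3 equiv), t-BuOOH (2.5 equiv), salicylic acid (0.1 equiv), CH2Cl2, 0 °C to rt
Reagents that add atoms: tert-butyl hydroperoxide, CC(C)(C)OO
Why: In this Sharpless catalytic SeO2/t-BuOOH allylic hydroxylation, the prenyl alkene is the only one not deactivated by an allylic acetate and is oxidised at its E-methyl, which fixes the E geometry of C5=C10; C7 is not touched.

**Step 5**
Reactants: 8 allylic alcohol
Product: 9 (2E,6E,8S,10E)-12-bromo-3,7,11-trimethyldodeca-2,6,10-triene-1,8-diyl diacetate
Conditions: CBr4, PPh3, CH2Cl2, −20 °C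
Reagents that add atoms: carbon tetrabromide, BrC(Br)(Br)Br
Why: The Appel reaction converts the primary allylic alcohol by SN2 under neutral conditions, so acetates, alkene geometry and C7 are kept.

**Step 6**
Reactants: 9 allylic bromide, 10 methyl 2-methyl-3-oxobutanoate
Product: 12 methyl (6E,9S,10E,14E)-9,16-diacetoxy-2,6,10,14-tetramethyl-3-oxohexadeca-6,10,14-trienoate (C2 epimers), via sodium lithium dianion 11 (not isolated)
Conditions: 10, NaH, then n-BuLi, THF, 0 °C; 9 (0.95 equiv), −78 to −30 °C; 1 M HCl quench
Reagents that add atoms: none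
Why: In the Weiler dianion alkylation, the more basic γ-carbanion displaces the allylic bromide by SN2 far faster than it adds to an acetate at low temperature; the C2 centre is enolisable and is erased in step 7.

**Step 7 (key step)**
Reactants: 12 acyclic β-keto ester
Product: 14 methyl 7β,15-diacetoxy-3-oxolabda-8(17),13E-dien-19-oate, via bicyclic C8 radical 13 (not isolated)
Conditions: Mn(OAc)3·2H2O (2.2 equiv), Cu(OAc)2·H2O (2 equiv), degassed AcOH (0.02 M), 25 °C; chromatography
Reagents that add atoms: none
Why: In this Snider-type oxidative free-radical polyene cyclisation, Mn(OAc)3 turns the enol into the electrophilic C4 radical, which closes 6-endo on E-C5=C10 and then 6-endo on E-C8=C9 through a chair–chair fold (H5 and H9 axial α, C20 axial β, side chain equatorial, CO2Me axial because the radical reacts with its two carbonyl dipoles opposed, as in the podocarpate series), Cu(OAc)2 then takes radical 13 to the least substituted alkene by oxidative elimination before it can build a further quaternary centre next to the acetoxy carbon, and the resident 7S centre makes the two mirror-image folds diastereomeric, so 14 (equatorial acetate) is isolated as one enantiomer after separation from the 7-axial fold isomer, at a fold ratio I assume to be no better than about 1:1.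

**Step 8**
Reactants: 14 3-oxo diacetate
Product: 16 methyl 7β,15-diacetoxylabda-8(17),13E-dien-19-oate, via tosylhydrazone 15 (not isolated)
Conditions: TsNHNH2 (1.5 equiv), THF–EtOH, 55 °C; catecholborane (3 equiv), CHCl3, −10 °C; NaOAc·3H2O, 60 °C
Reagents that add atoms: none
Why: In this Caglioti deoxygenation (Kabalka catecholborane variant), hydride adds to the C=N bond, sulfinate leaves and the diazene loses N2, under conditions that spare esters, allylic acetates and alkenes; no stereocentre is affected because C4 is quaternary.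

**Step 9**
Reactants: 16 diacetate
Product: 17 methyl 7β-acetoxy-15-hydroxylabda-8(17),13E-dien-19-oate (target)
Conditions: K2CO3 (0.3 equiv), MeOH, 0 °C, stopped when 16 is consumed
Reagents that add atoms: none
Why: In this Zemplén-type transesterification, the unhindered primary allylic acetate exchanges much faster than the ring-bound secondary acetate, and the axial neopentyl methyl ester is inert; no stereocentre is touched.

**Compound list**
1 | geranyl acetate | CC(C)=CCC/C(C)=C/COC(C)=O | starting material
2 | 8-oxogeranyl acetate | O=C/C(C)=C/CC/C(C)=C/COC(C)=O | intermediate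
3 | prenyl bromide | CC(C)=CCBr | starting material
4 | prenylmagnesium bromide | CC(C)=CC[Mg]Br | intermediate
5 | 4,4,5,5-tetramethyl-2-(2-methylbut-3-en-2-yl)-1,3,2-dioxaborolane | C=CC(C)(C)B1OC(C)(C)C(C)(C)O1 | intermediate
6 | pinacol borate ester of the (8S)-alcohol | CC(C)=CC[C@H](OB1OC(C)(C)C(C)(C)O1)/C(C)=C/CC/C(C)=C/COC(C)=O | intermediate
7 | (2E,6E,8S)-3,7,11-trimethyldodeca-2,6,10-triene-1,8-diyl diacetate | CC(C)=CC[C@H](OC(C)=O)/C(C)=C/CC/C(C)=C/COC(C)=O | intermediate
8 | (2E,6E,8S,10E)-12-hydroxy diacetate | OC/C(C)=C/C[C@H](OC(C)=O)/C(C)=C/CC/C(C)=C/COC(C)=O | intermediate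
9 | (2E,6E,8S,10E)-12-bromo diacetate | BrC/C(C)=C/C[C@H](OC(C)=O)/C(C)=C/CC/C(C)=C/COC(C)=O | intermediate
10 | methyl 2-methyl-3-oxobutanoate | COC(=O)C(C)C(C)=O | starting material
11 | sodium lithium dianion of 10 | [Na+].[Li+].[CH2-]C(=O)[C-](C)C(=O)OC | intermediate
12 | methyl (6E,9S,10E,14E)-9,16-diacetoxy-2,6,10,14-tetramethyl-3-oxohexadeca-6,10,14-trienoate | COC(=O)C(C)C(=O)CC/C(C)=C/C[C@H](OC(C)=O)/C(C)=C/CC/C(C)=C/COC(C)=O | intermediate
13 | bicyclic tertiary C8 radical | C[C]1[C@@H](OC(C)=O)C[C@@H]2[C@](C)(CCC(=O)[C@]2(C)C(=O)OC)[C@H]1CC/C(C)=C/COC(C)=O | intermediate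
14 | methyl 7β,15-diacetoxy-3-oxolabda-8(17),13E-dien-19-oate | C=C1[C@@H](OC(C)=O)C[C@@H]2[C@](C)(CCC(=O)[C@]2(C)C(=O)OC)[C@H]1CC/C(C)=C/COC(C)=O | intermediate
15 | C3 tosylhydrazone of 14 | C=C1[C@@H](OC(C)=O)C[C@@H]2[C@](C)(CCC(=NNS(=O)(=O)c3ccc(C)cc3)[C@]2(C)C(=O)OC)[C@H]1CC/C(C)=C/COC(C)=O | intermediate
16 | methyl 7β,15-diacetoxylabda-8(17),13E-dien-19-oate | C=C1[C@@H](OC(C)=O)C[C@@H]2[C@](C)(CCC[C@]2(C)C(=O)OC)[C@H]1CC/C(C)=C/COC(C)=O | intermediate
17 | methyl 7β-acetoxy-15-hydroxylabda-8(17),13E-dien-19-oate | C=C1[C@@H](OC(C)=O)C[C@@H]2[C@](C)(CCC[C@]2(C)C(=O)OC)[C@H]1CC/C(C)=C/CO | target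

**Total step count:** 9. **Longest linear sequence:** 8 (1 → 2 → 7 → 8 → 9 → 12 → 14 → 16 → 17).

**The three steps most likely to fail**

*Step 7.* There are three main dangers.
- C7 is remote from the first C–C bond, so fold selection is weak. In the ring B closure an equatorial acetate also eclipses the C17 methyl (A(1,2) strain), so the unwanted fold may even be preferred.
- Radical 13 may close a third ring on C13=C14.
- A C8 cation may be captured by the neighbouring acetate.

The fallback sets out from 12 and comes back at 14. NaH and PhSeCl give the α-phenylselanyl β-keto ester F1. Sunlamp irradiation in benzene (0.3 M) runs the same two closures as a phenylselanyl group-transfer chain. Transfer from F1 caps the C8 radical at a rate set by concentration and gives the tertiary C8 selenide F2. H2O2 with pyridine oxidises it to the selenoxide F3, whose syn-elimination towards the C17 methyl gives 14. This removes the metal oxidants and any cationic pathway. The fold isomers must still be separated.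

*Step 6.* The dianion may attack the two acetates or act as a base on 9. The fallback sets out from 9 and comes back at 12. The monoanion of 2,2,5,6-tetramethyl-1,3-dioxin-4-one (LiN(iPr)2, THF–DMPU, −78 °C) is alkylated at its 6-methyl group by 9 and gives the chain-extended dioxinone F4. Heating F4 in toluene–MeOH (110 °C) brings about a retro-[4+2] reaction to the acylketene F5, which MeOH traps as 12.

*Step 8.* The C3 ketone next to the quaternary C4 may not form the hydrazone. The fallback sets out from 14 and comes back at 16. NaBH4 (MeOH, −20 °C, attack from the open α face) gives the 3β-alcohol F6. 1,1'-Thiocarbonyldiimidazole (DMAP, toluene, 80 °C) gives the imidazolylthiocarbonate F7. Barton–McCombie reduction (Bu3SnH, AIBN, toluene, 90 °C) then gives 16.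

**Further compounds**
F1 | step 7 | methyl (6E,9S,10E,14E)-9,16-diacetoxy-2,6,10,14-tetramethyl-3-oxo-2-(phenylselanyl)hexadeca-6,10,14-trienoate | COC(=O)C(C)([Se]c1ccccc1)C(=O)CC/C(C)=C/C[C@H](OC(C)=O)/C(C)=C/CC/C(C)=C/COC(C)=O
F2 | step 7 | methyl 7β,15-diacetoxy-3-oxo-8-(phenylselanyl)labd-13E-en-19-oate | CC1([Se]c3ccccc3)[C@@H](OC(C)=O)C[C@@H]2[C@](C)(CCC(=O)[C@]2(C)C(=O)OC)[C@H]1CC/C(C)=C/COC(C)=O
F3 | step 7 | selenoxide of F2 | CC1([Se](=O)c3ccccc3)[C@@H](OC(C)=O)C[C@@H]2[C@](C)(CCC(=O)[C@]2(C)C(=O)OC)[C@H]1CC/C(C)=C/COC(C)=O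
F4 | step 6 | 6-alkylated 2,2,5-trimethyl-1,3-dioxin-4-one | CC1=C(CC/C(C)=C/C[C@H](OC(C)=O)/C(C)=C/CC/C(C)=C/COC(C)=O)OC(C)(C)OC1=O
F5 | step 6 | acylketene from F4 | O=C=C(C)C(=O)CC/C(C)=C/C[C@H](OC(C)=O)/C(C)=C/CC/C(C)=C/COC(C)=O
F6 | step 8 | methyl 7β,15-diacetoxy-3β-hydroxylabda-8(17),13E-dien-19-oate | C=C1[C@@H](OC(C)=O)C[C@@H]2[C@](C)(CC[C@H](O)[C@]2(C)C(=O)OC)[C@H]1CC/C(C)=C/COC(C)=O
F7 | step 8 | 3β-O-(imidazol-1-ylthiocarbonyl) derivative of F6 | C=C1[C@@H](OC(C)=O)C[C@@H]2[C@](C)(CC[C@H](OC(=S)n3ccnc3)[C@]2(C)C(=O)OC)[C@H]1CC/C(C)=C/COC(C)=O
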